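## Retrosynthetic overview

1. The ten-membered carbocycle is closed last, at C9–C10, by an intramolecular B-alkyl Suzuki–Miyaura macrocyclization of an open-chain vinyl iodide/terminal alkene; this fixes the (E)-C1=C10 olefin and delivers the target directly.
2. The open chain comes from a catalyst-controlled anti-allylboration (C6–C7, sets C6 and C7) of an epoxy aldehyde with an (E)-γ-isopropylallylboronate (fragment C).
3. The oxirane (C4, C5) is installed before that by Sharpless epoxidation of a primary allylic alcohol. C3 is set earlier by asymmetric propargylboration of enal fragment B with 1-methylallenylboronate fragment A, and the alkyne becomes the (E)-vinyl iodide by hydrozirconation–iodination.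
4. Both esters are put on the open chain. Ring order: oxirane first (step 10), carbocycle last (step 17).

Conventions: C-numbers are germacrane positions of the target (ring C1–C10; C1=C10 olefin, C3 OAng, C4/C5 oxirane, C6 OAc, C7 iPr); the target is (3S,4R,5R,6R,7S). TRIP = 3,3'-bis(2,4,6-triisopropylphenyl)-1,1'-binaphthyl-2,2'-diyl hydrogen phosphate. Bpin = pinacolatoboryl.

Assumption: (R)-TRIP delivers the allyl/propargyl group to the Re face of RCHO, as for aryl and alkenyl aldehydes; if the sense is opposite, the antipodal catalyst is used in steps 5 and 15.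

## Route

Step 1
Reactants: 1 but-2-yn-1-ol
Product: 2 but-2-yn-1-yl methyl carbonate
Conditions: ClCO2Me, pyridine, CH2Cl2, 0 °C → rt
Reagents that add atoms: methyl chloroformate COC(=O)Cl
Why: O-acylation of the primary propargylic alcohol (carbonate formation) installs the leaving group for the borylation and creates no stereocentre.

Step 2
Reactants: 2 but-2-yn-1-yl methyl carbonate
Product: 3 2-(buta-2,3-dien-2-yl)-4,4,5,5-tetramethyl-1,3,2-dioxaborolane (fragment A)
Conditions: B2pin2, CuCl (5 mol%), KOtBu (5 mol%), Xantphos (5 mol%), THF, rt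
Reagents that add atoms: bis(pinacolato)diboron CC1(C)OB(OC1(C)C)B1OC(C)(C)C(C)(C)O1
Why: Copper-catalysed SN2'-type borylation of a propargylic carbonate puts boron on the alkyne carbon remote from the leaving group, giving the 1-methylallenylboronate regiospecifically.

Step 3
Reactants: 4 3-methylbut-2-en-1-ol (prenol)
Product: 5 tert-butyldimethyl[(3-methylbut-2-en-1-yl)oxy]silane
Conditions: TBSCl, imidazole, CH2Cl2, 0 °C → rt
Reagents that add atoms: tert-butyldimethylsilyl chloride CC(C)(C)[Si](C)(C)Cl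
Why: Imidazole-promoted silylation protects the primary alcohol as a TBS ether that survives every step up to step 9.

Step 4
Reactants: 5 tert-butyldimethyl[(3-methylbut-2-en-1-yl)oxy]silane
Product: 7 (2E)-4-[(tert-butyldimethylsilyl)oxy]-2-methylbut-2-enal (fragment B), via allylic alcohol 6 (not isolated)
Conditions: SeO2 (cat.), t-BuOOH, salicylic acid (cat.), CH2Cl2, rt; then MnO2, CH2Cl2, rt
Reagents that add atoms: tert-butyl hydroperoxide CC(C)(C)OO
Why: Riley allylic oxidation (ene reaction then [2,3]-sigmatropic shift) attacks the (E)-methyl of the trisubstituted alkene, and MnO2 converges alcohol and aldehyde to the (E)-enal.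

Step 5
Reactants: 7 (2E)-4-[(tert-butyldimethylsilyl)oxy]-2-methylbut-2-enal; 3 2-(buta-2,3-dien-2-yl)-4,4,5,5-tetramethyl-1,3,2-dioxaborolane
Product: 9 (2E,4S)-1-[(tert-butyldimethylsilyl)oxy]-3-methyloct-2-en-6-yn-4-ol, via O-boryl ether 8 (not isolated)
Conditions: (S)-TRIP (10 mol%), 4 Å MS, toluene, −20 °C; aq. NaHCO3 work-up
Reagents that add atoms: none
Why: Chiral phosphoric acid-catalysed asymmetric propargylboration (SE2' addition through a closed six-membered transition state) delivers the CH2 terminus of the allenylboronate to the Si face of the aldehyde under (S)-TRIP control, which sets C3 as S and gives only the homopropargylic methyl alkyne.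

Step 6
Reactants: 9 (2E,4S)-1-[(tert-butyldimethylsilyl)oxy]-3-methyloct-2-en-6-yn-4-ol
Product: 11 (2E,4S,6E)-1-[(tert-butyldimethylsilyl)oxy]-7-iodo-3-methylocta-2,6-dien-4-ol, via bis-zirconocene adduct 10 (not isolated)
Conditions: Cp2Zr(H)Cl (3 equiv), THF, rt → 45 °C; then I2, THF, 0 °C
Reagents that add atoms: iodine II
Why: syn-Hydrozirconation places zirconium on the less hindered, methyl-bearing alkyne carbon after equilibration and iodinolysis goes with retention, so the (E)-2-iodoalkene with iodine trans to C2 is formed (hydrozirconation–iodination).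

Step 7
Reactants: 12 angelic acid, (2Z)-2-methylbut-2-enoic acid (2 equiv)
Product: 13 angelic anhydride, (2Z)-2-methylbut-2-enoic anhydride
Conditions: DCC (0.5 equiv), CH2Cl2, 0 °C → rt
Reagents that add atoms: none
Why: Carbodiimide dehydration to the symmetrical anhydride uses no nucleophilic catalyst, so the (Z)-geometry of the acid is kept.

Step 8
Reactants: 11 (2E,4S,6E)-1-[(tert-butyldimethylsilyl)oxy]-7-iodo-3-methylocta-2,6-dien-4-ol; 13 angelic anhydride
Product: 15 (2E,4S,6E)-1-[(tert-butyldimethylsilyl)oxy]-7-iodo-3-methylocta-2,6-dien-4-yl (2Z)-2-methylbut-2-enoate, via lithium alkoxide 14 (not isolated)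
Conditions: LiN(SiMe3)2 (1.1 equiv), THF, −78 °C; then 13, −78 → 0 °C
Reagents that add atoms: none
Why: Acylation of the preformed lithium alkoxide by the anhydride (nucleophilic acyl substitution without amine or DMAP catalysis) gives the angelate without Z to E isomerisation, and C3 keeps its configuration because its C–O bond is not touched.

Step 9
Reactants: 15 (2E,4S,6E)-1-[(tert-butyldimethylsilyl)oxy]-7-iodo-3-methylocta-2,6-dien-4-yl (2Z)-2-methylbut-2-enoate
Product: 16 (2E,4S,6E)-1-hydroxy-7-iodo-3-methylocta-2,6-dien-4-yl (2Z)-2-methylbut-2-enoate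
Conditions: HF·pyridine, pyridine, THF, 0 °C → rt
Reagents that add atoms: none
Why: Buffered fluoride desilylation frees the primary allylic alcohol while the angelate, the vinyl iodide and both alkenes are inert, and acyl migration is impossible across the (E)-alkene.

Step 10
Reactants: 16 (2E,4S,6E)-1-hydroxy-7-iodo-3-methylocta-2,6-dien-4-yl (2Z)-2-methylbut-2-enoate
Product: 17 (1S,3E)-1-[(2R,3R)-3-(hydroxymethyl)-2-methyloxiran-2-yl]-4-iodopent-3-en-1-yl (2Z)-2-methylbut-2-enoate
Conditions: Ti(OiPr)4, D-(−)-diisopropyl tartrate, t-BuOOH, 4 Å MS, CH2Cl2, −20 °C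
Reagents that add atoms: tert-butyl hydroperoxide CC(C)(C)OO
Why: Sharpless asymmetric epoxidation of the geraniol-type (E)-trisubstituted primary allylic alcohol is reagent-controlled, and the D-tartrate delivers oxygen to the face opposite to that of the L-tartrate/geraniol case, giving the (4R,5R)-oxirane while the vinyl iodide and the angelate alkene stay untouched.

Step 11
Reactants: 17 (1S,3E)-1-[(2R,3R)-3-(hydroxymethyl)-2-methyloxiran-2-yl]-4-iodopent-3-en-1-yl (2Z)-2-methylbut-2-enoate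
Product: 18 (1S,3E)-1-[(2R,3S)-3-formyl-2-methyloxiran-2-yl]-4-iodopent-3-en-1-yl (2Z)-2-methylbut-2-enoate
Conditions: Dess–Martin periodinane, NaHCO3, CH2Cl2, 0 °C → rt
Reagents that add atoms: none
Why: Buffered Dess–Martin oxidation gives the epoxy aldehyde without epimerising C5 or opening the oxirane (the descriptor at C5 changes only because the CIP priorities change).

Step 12
Reactants: 19 2-methylpropanal; 20 vinylmagnesium bromide
Product: 21 4-methylpent-1-en-3-ol (racemic)
Conditions: THF, 0 °C → rt; aqueous work-up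
Reagents that add atoms: none
Why: Grignard 1,2-addition gives the racemic allylic alcohol, whose stereocentre is erased in step 14.

Step 13
Reactants: 21 4-methylpent-1-en-3-ol
Product: 22 4-methylpent-1-en-3-yl acetate (racemic)
Conditions: Ac2O, pyridine, DMAP (cat.), CH2Cl2, rt
Reagents that add atoms: acetic anhydride CC(=O)OC(C)=O
Why: DMAP-catalysed acetylation turns the alcohol into the leaving group needed for π-allyl formation.

Step 14
Reactants: 22 4-methylpent-1-en-3-yl acetate
Product: 23 4,4,5,5-tetramethyl-2-[(2E)-4-methylpent-2-en-1-yl]-1,3,2-dioxaborolane (fragment C)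
Conditions: B2pin2, Pd2(dba)3 (2.5 mol%), DMSO, 50 °C
Reagents that add atoms: bis(pinacolato)diboron CC1(C)OB(OC1(C)C)B1OC(C)(C)C(C)(C)O1
Why: Palladium-catalysed Miyaura allylic borylation goes through the syn π-allyl complex and boron is delivered to the unsubstituted terminus, giving the linear (E)-allylboronate.

Step 15
Reactants: 18 (1S,3E)-1-[(2R,3S)-3-formyl-2-methyloxiran-2-yl]-4-iodopent-3-en-1-yl (2Z)-2-methylbut-2-enoate; 23 4,4,5,5-tetramethyl-2-[(2E)-4-methylpent-2-en-1-yl]-1,3,2-dioxaborolane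
Product: 25 (1S,3E)-1-{(2R,3R)-3-[(1R,2R)-1-hydroxy-2-(propan-2-yl)but-3-en-1-yl]-2-methyloxiran-2-yl}-4-iodopent-3-en-1-yl (2Z)-2-methylbut-2-enoate, via O-boryl ether 24 (not isolated)
Conditions: (R)-TRIP (10 mol%), 4 Å MS, toluene, −30 °C; aq. NaHCO3 work-up
Reagents that add atoms: none
Why: Chiral phosphoric acid-catalysed allylboration through a chair Zimmerman–Traxler transition state makes the (E)-boronate give the 6,7-anti adduct, (R)-TRIP directs attack to the Re face of the aldehyde (C6 R, C7 with iPr anti to the oxygen), and this is expected to match the Felkin–Anh/Cornforth preference of the epoxy aldehyde for the 5,6-anti product.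

Step 16
Reactants: 25 (1S,3E)-1-{(2R,3R)-3-[(1R,2R)-1-hydroxy-2-(propan-2-yl)but-3-en-1-yl]-2-methyloxiran-2-yl}-4-iodopent-3-en-1-yl (2Z)-2-methylbut-2-enoate
Product: 26 (1S,3E)-1-{(2R,3R)-3-[(1R,2R)-1-(acetyloxy)-2-(propan-2-yl)but-3-en-1-yl]-2-methyloxiran-2-yl}-4-iodopent-3-en-1-yl (2Z)-2-methylbut-2-enoate
Conditions: Ac2O, pyridine, DMAP (cat.), CH2Cl2, 0 °C → rt
Reagents that add atoms: acetic anhydride CC(=O)OC(C)=O
Why: DMAP-catalysed acetylation of the C6 hydroxyl proceeds with retention and non-basic conditions avoid Payne rearrangement of the epoxy alcohol.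

Step 17
Reactants: 26 (1S,3E)-1-{(2R,3R)-3-[(1R,2R)-1-(acetyloxy)-2-(propan-2-yl)but-3-en-1-yl]-2-methyloxiran-2-yl}-4-iodopent-3-en-1-yl (2Z)-2-methylbut-2-enoate
Product: 28 CNP0180504.2 [(3S,4R,5R,6R,7S)-6-acetoxy-4,5-epoxygermacr-1(10)E-en-3-yl angelate], via B-alkyl-9-BBN 27 (not isolated)
Conditions: 9-BBN (2 equiv), THF, rt; then syringe-pump addition to Pd(dppf)Cl2 (20 mol%), AsPh3, Cs2CO3, DMF/THF/H2O, 1 mM, rt → 45 °C
Reagents that add atoms: none
Why: Anti-Markovnikov hydroboration of the only monosubstituted alkene followed by intramolecular B-alkyl Suzuki–Miyaura macrocyclization under high dilution forms C9–C10 with retention of the vinyl iodide geometry, so the (E)-C1=C10 olefin is fixed and no stereocentre is touched.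

## Compound list

1 | but-2-yn-1-ol | CC#CCO | starting material
2 | but-2-yn-1-yl methyl carbonate | CC#CCOC(=O)OC | intermediate
3 | 2-(buta-2,3-dien-2-yl)-4,4,5,5-tetramethyl-1,3,2-dioxaborolane (fragment A) | C=C=C(C)B1OC(C)(C)C(C)(C)O1 | intermediate
4 | 3-methylbut-2-en-1-ol | CC(C)=CCO | starting material
5 | tert-butyldimethyl[(3-methylbut-2-en-1-yl)oxy]silane | CC(C)=CCO[Si](C)(C)C(C)(C)C | intermediate
6 | (2E)-4-[(tert-butyldimethylsilyl)oxy]-2-methylbut-2-en-1-ol | OC/C(C)=C/CO[Si](C)(C)C(C)(C)C | intermediate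
7 | (2E)-4-[(tert-butyldimethylsilyl)oxy]-2-methylbut-2-enal (fragment B) | O=C/C(C)=C/CO[Si](C)(C)C(C)(C)C | intermediate
8 | O-pinacolatoboryl ether of 9 | CC#CC[C@H](OB1OC(C)(C)C(C)(C)O1)/C(C)=C/CO[Si](C)(C)C(C)(C)C | intermediate
9 | (2E,4S)-1-[(tert-butyldimethylsilyl)oxy]-3-methyloct-2-en-6-yn-4-ol | CC#CC[C@H](O)/C(C)=C/CO[Si](C)(C)C(C)(C)C | intermediate
10 | bis-zirconocene adduct of 9: Cp2Zr(Cl) on C7 (where 11 carries iodine) and Cp2Zr(Cl) on O4 | C/C(=C\C[C@H](O[Zr](Cl)(C1C=CC=C1)C1C=CC=C1)/C(C)=C/CO[Si](C)(C)C(C)(C)C)[Zr](Cl)(C1C=CC=C1)C1C=CC=C1 | intermediate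
11 | (2E,4S,6E)-1-[(tert-butyldimethylsilyl)oxy]-7-iodo-3-methylocta-2,6-dien-4-ol | C/C(I)=C\C[C@H](O)/C(C)=C/CO[Si](C)(C)C(C)(C)C | intermediate
12 | angelic acid, (2Z)-2-methylbut-2-enoic acid | C/C=C(/C)C(=O)O | starting material
13 | angelic anhydride, (2Z)-2-methylbut-2-enoic anhydride | C/C=C(/C)C(=O)OC(=O)/C(C)=C\C | intermediate
14 | lithium (2E,4S,6E)-1-[(tert-butyldimethylsilyl)oxy]-7-iodo-3-methylocta-2,6-dien-4-olate | C/C(I)=C\C[C@H]([O-])/C(C)=C/CO[Si](C)(C)C(C)(C)C.[Li+] | intermediate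
15 | (2E,4S,6E)-1-[(tert-butyldimethylsilyl)oxy]-7-iodo-3-methylocta-2,6-dien-4-yl (2Z)-2-methylbut-2-enoate | C/C=C(/C)C(=O)O[C@@H](C/C=C(\C)I)/C(C)=C/CO[Si](C)(C)C(C)(C)C | intermediate
16 | (2E,4S,6E)-1-hydroxy-7-iodo-3-methylocta-2,6-dien-4-yl (2Z)-2-methylbut-2-enoate | C/C=C(/C)C(=O)O[C@@H](C/C=C(\C)I)/C(C)=C/CO | intermediate
17 | (1S,3E)-1-[(2R,3R)-3-(hydroxymethyl)-2-methyloxiran-2-yl]-4-iodopent-3-en-1-yl (2Z)-2-methylbut-2-enoate | C/C=C(/C)C(=O)O[C@@H](C/C=C(\C)I)[C@@]1(C)O[C@@H]1CO | intermediate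
18 | (1S,3E)-1-[(2R,3S)-3-formyl-2-methyloxiran-2-yl]-4-iodopent-3-en-1-yl (2Z)-2-methylbut-2-enoate | C/C=C(/C)C(=O)O[C@@H](C/C=C(\C)I)[C@@]1(C)O[C@@H]1C=O | intermediate
19 | 2-methylpropanal | CC(C)C=O | starting material
20 | vinylmagnesium bromide | C=C[Mg]Br | starting material
21 | 4-methylpent-1-en-3-ol (racemic) | CC(C)C(O)C=C | intermediate
22 | 4-methylpent-1-en-3-yl acetate (racemic) | CC(C)C(OC(C)=O)C=C | intermediate
23 | 4,4,5,5-tetramethyl-2-[(2E)-4-methylpent-2-en-1-yl]-1,3,2-dioxaborolane (fragment C) | CC(C)/C=C/CB1OC(C)(C)C(C)(C)O1 | intermediate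
24 | O-pinacolatoboryl ether of 25 | C/C=C(/C)C(=O)O[C@@H](C/C=C(\C)I)[C@@]1(C)O[C@@H]1[C@H](OB2OC(C)(C)C(C)(C)O2)[C@H](C(C)C)C=C | intermediate
25 | (1S,3E)-1-{(2R,3R)-3-[(1R,2R)-1-hydroxy-2-(propan-2-yl)but-3-en-1-yl]-2-methyloxiran-2-yl}-4-iodopent-3-en-1-yl (2Z)-2-methylbut-2-enoate | C/C=C(/C)C(=O)O[C@@H](C/C=C(\C)I)[C@@]1(C)O[C@@H]1[C@H](O)[C@H](C(C)C)C=C | intermediate
26 | (1S,3E)-1-{(2R,3R)-3-[(1R,2R)-1-(acetyloxy)-2-(propan-2-yl)but-3-en-1-yl]-2-methyloxiran-2-yl}-4-iodopent-3-en-1-yl (2Z)-2-methylbut-2-enoate | C/C=C(/C)C(=O)O[C@@H](C/C=C(\C)I)[C@@]1(C)O[C@@H]1[C@H](OC(C)=O)[C@H](C(C)C)C=C | intermediate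
27 | 9-BBN adduct of 26: (1R,2S)-1-(acetyloxy)-4-(9-borabicyclo[3.3.1]nonan-9-yl)-2-(propan-2-yl)butyl side chain | C/C=C(/C)C(=O)O[C@@H](C/C=C(\C)I)[C@@]1(C)O[C@@H]1[C@H](OC(C)=O)[C@H](C(C)C)CCB2C3CCCC2CCC3 | intermediate
28 | CNP0180504.2, (3S,4R,5R,6R,7S)-6-acetoxy-4,5-epoxygermacr-1(10)E-en-3-yl angelate | C/C=C(/C)C(=O)O[C@H]1C/C=C(\C)CC[C@@H](C(C)C)[C@@H](OC(C)=O)[C@H]2O[C@]12C | target

## Summary

Total step count: 17.
Longest linear sequence: 11 steps (1, 2, 5, 6, 8, 9, 10, 11, 15, 16, 17; the branch 3, 4 into step 5 is equally long).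

Steps most likely to fail:

Step 17 (macrocyclization). A ten-membered ring is the hardest size for B-alkyl Suzuki closure; protodeboronation, oligomers or ester cleavage by the aqueous base may win. The fallback closes the same bond with a different organometallic under base-free conditions. It sets out from 26: the 9-BBN adduct 27 is oxidised (NaBO3·4H2O) to the primary alcohol (1S,3E)-1-{(2R,3R)-3-[(1R,2S)-1-(acetyloxy)-4-hydroxy-2-(propan-2-yl)butyl]-2-methyloxiran-2-yl}-4-iodopent-3-en-1-yl (2Z)-2-methylbut-2-enoate F7. This is converted (I2, PPh3, imidazole) to the primary iodide, the 4-iodobutyl analogue F8. Selective zinc insertion into the alkyl iodide (Zn, LiCl, THF, 25 °C) gives the alkylzinc iodide F9, and intramolecular Negishi coupling with the vinyl iodide (Pd(PtBu3)2, THF/NMP, high dilution) comes back to the route at 28.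

Step 15 (allylboration of the epoxy aldehyde). The acid catalyst may open the oxirane, which carries a neighbouring acyloxy group, or the facial selectivity may be low. The fallback inverts the order of epoxidation and allylation. It sets out from 16: MnO2 gives the enal (2E,4S,6E)-7-iodo-3-methyl-1-oxoocta-2,6-dien-4-yl (2Z)-2-methylbut-2-enoate F4. The (R)-TRIP-catalysed allylboration with 23 is run on this robust enal and gives, through its O-pinacolatoboryl ether F5, the dienol (3R,4R,5E,7S,9E)-4-hydroxy-10-iodo-6-methyl-3-(propan-2-yl)undeca-1,5,9-trien-7-yl (2Z)-2-methylbut-2-enoate F6. The oxirane is then installed by Sharpless epoxidation in its secondary-alcohol mode (Ti(OiPr)4, D-(−)-diisopropyl tartrate, t-BuOOH). The (R)-carbinol is the fast-reacting, erythro-selective substrate for this tartrate, although the methyl cis to the carbinol will slow it. This comes back to the route at 25.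

Step 5 (propargylboration with the methyl-substituted allenylboronate). The extra methyl next to boron may lower rate or ee, and this substituted reagent is less precedented than the parent. The fallback sets out from 7: the same (S)-TRIP catalysis is run with commercial allenylboronic acid pinacol ester and gives, through the O-pinacolatoboryl ether F1, the terminal alkyne (2E,4S)-1-[(tert-butyldimethylsilyl)oxy]-3-methylhept-2-en-6-yn-4-ol F2. The alkyne methyl is then added in a separate C–C bond formation: double deprotonation (n-BuLi, 2.1 equiv, THF/DMPU, −78 °C) gives the dilithium alkoxide acetylide F3, and C-selective alkylation with MeI (1.0 equiv) comes back to the route at 9.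

## Further compounds

F1 | step 5 | O-pinacolatoboryl ether of F2 | C#CC[C@H](OB1OC(C)(C)C(C)(C)O1)/C(C)=C/CO[Si](C)(C)C(C)(C)C
F2 | step 5 | (2E,4S)-1-[(tert-butyldimethylsilyl)oxy]-3-methylhept-2-en-6-yn-4-ol | C#CC[C@H](O)/C(C)=C/CO[Si](C)(C)C(C)(C)C
F3 | step 5 | dilithium alkoxide acetylide of F2 | [Li+].[Li+].[C-]#CC[C@H]([O-])/C(C)=C/CO[Si](C)(C)C(C)(C)C
F4 | step 15 | (2E,4S,6E)-7-iodo-3-methyl-1-oxoocta-2,6-dien-4-yl (2Z)-2-methylbut-2-enoate | C/C=C(/C)C(=O)O[C@@H](C/C=C(\C)I)/C(C)=C/C=O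
F5 | step 15 | O-pinacolatoboryl ether of F6 | C/C=C(/C)C(=O)O[C@@H](C/C=C(\C)I)/C(C)=C/[C@H](OB1OC(C)(C)C(C)(C)O1)[C@H](C(C)C)C=C
F6 | step 15 | (3R,4R,5E,7S,9E)-4-hydroxy-10-iodo-6-methyl-3-(propan-2-yl)undeca-1,5,9-trien-7-yl (2Z)-2-methylbut-2-enoate | C/C=C(/C)C(=O)O[C@@H](C/C=C(\C)I)/C(C)=C/[C@H](O)[C@H](C(C)C)C=C
F7 | step 17 | (1S,3E)-1-{(2R,3R)-3-[(1R,2S)-1-(acetyloxy)-4-hydroxy-2-(propan-2-yl)butyl]-2-methyloxiran-2-yl}-4-iodopent-3-en-1-yl (2Z)-2-methylbut-2-enoate | C/C=C(/C)C(=O)O[C@@H](C/C=C(\C)I)[C@@]1(C)O[C@@H]1[C@H](OC(C)=O)[C@H](C(C)C)CCO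
F8 | step 17 | (1S,3E)-1-{(2R,3R)-3-[(1R,2S)-1-(acetyloxy)-4-iodo-2-(propan-2-yl)butyl]-2-methyloxiran-2-yl}-4-iodopent-3-en-1-yl (2Z)-2-methylbut-2-enoate | C/C=C(/C)C(=O)O[C@@H](C/C=C(\C)I)[C@@]1(C)O[C@@H]1[C@H](OC(C)=O)[C@H](C(C)C)CCI
F9 | step 17 | alkylzinc iodide from F8 (Zn–I on the terminal carbon of the butyl chain) | C/C=C(/C)C(=O)O[C@@H](C/C=C(\C)I)[C@@]1(C)O[C@@H]1[C@H](OC(C)=O)[C@H](C(C)C)CC[Zn]I
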